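All runs are calculated on assumed constants; noise was put on by code.

- Reckon each flask by one number: the L curves run nearly straight after a short lag, as a steady feed from the solid would give.

| flask | Z | Q | temperature | remark | time |
|---|---|---|---|---|---|
| alpha | 11 mM | 51 mM | 85 °C | run made earlier |  |
| beta | 26 mM | 51 mM | 105 °C | run made earlier |  |
| Thursday's | 17 mM | 51.0 mM | 90 °C |  | 3.0 min |
| Friday's | 17 mM | 51.0 mM | 120 °C |  | 3.0 min |
| Saturday's | 17 mM | 51.0 mM | 105 °C |  | 3.0 min |

- alpha (time / min: L / %): 0.200: 0.2; 0.333: 1.0; 0.500: 2.6; 0.833: 4.1; 1.33: 8.5; 2.50: 20.3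
- beta (time / s: L / %): 10.0: 0.8; 15.0: 1.8; 25.0: 2.7; 40.0: 4.1; 80.0: 10.4

(each reading ± 0.5 percentage points)

- the best flask by amount of L, in percent of the Z charged; "all alike" if 1.5 percentage points covers them all (Thursday's / Friday's / Saturday's / all alike)
- amount of L at the end, in percent of the Z charged, Thursday's
- amount of L at the end, in percent of the Z charged, Friday's
- amount of L at the end, in percent of the Z charged, Saturday's

- solid, in amounts per volume of the solution: Z
- steps thought possible: Z <-> J; Q + G <-> D; D <-> E; J -> L; J <-> G
- at the start none of Z is in solution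
- what has only dissolved of Z counts as not reacted

- Taking the gain in L as independent of the charge and carrying it to a charge of 17 mM, the last readings give 0.0653 /min of the charge at 85 °C and 0.145 /min at 105 °C, with lags read as 0.487 min and 0.233 min.
- Saturday's, at the temperature of the beta run, gets 40.0%: this is the feed number, the rate times the time after the lag, or the fraction of the charge passed on to L while the feed holds.
- With the same factor per degree, Thursday's has a rate of 0.0796 /min and a feed number of 20.0%, and Friday's reaches 72.6%, so Friday's leads.
- One number is not safe for Friday's: per own charge the two runs gain 0.101 /min and 0.0945 /min, which leaves charge and temperature tangled, and 120 °C lies above both runs, so 72.6% stands as a high end.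
- The forecast gives 24%, 55% and 37% for Thursday's, Friday's and Saturday's, with Friday's best, from a “saturation-limited picture”, and its figure for Friday's is lower than 72.6%.
- The flasks give 22.1%, 47.3% and 38.9%, with Friday's best.

    Z ⇌ J, rate k1*(cs1 - [J]) while solid is left; crystals form when [J] > cs1 (solubility = 1.80 mM, k = 0.0270 /s)
    Q + G ⇌ D (K = 560 /M, k = 0.180 /M/s, Ea = 71.0 kJ/mol, ΔH = −27.0 kJ/mol)
    D ⇌ E (K = 0.900, k = 0.0160 /s, Ea = 86.0 kJ/mol, ΔH = −8.00 kJ/mol)
    J → L (k = 0.0320 /s, Ea = 105 kJ/mol)
    J ⇌ G (K = 0.670, k = 0.0580 /s, Ea = 86.0 kJ/mol, ΔH = −58.0 kJ/mol)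
    (constants at 90 °C)

- At the end of Friday's, J stands at 0.587% of the charge, far less than the 10.6% that the solution can hold; the dissolving of Z is the rate-limiting step there, and with its rate the feed number of Friday's becomes 48.6%, while 51.3% of the Z is still solid. Saturday's gives an L of 38.9% beside its feed number of 40.0%, and Thursday's, read at 2.0 min, has a feed number of 12.0% beside an L of 13.7%.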